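Friday's run has its scavenger charge above its electrophile charge, and Thursday's run, with less scavenger, reads alike in percent up to 2.50 h, but at 8.00 h Thursday's run has more electrophile left, 52.3% against 46.8%.

| flask | electrophile | nucleophile | free base | scavenger | remark | time |
|---|---|---|---|---|---|---|
| Friday's | 0.034 M | 0.065 M | 0.075 M | 0.050 M | run made earlier |  |
| Thursday's | 0.050 M | 0.065 M | 0.075 M | 0.025 M | run made earlier |  |
| north-west | 0.050 M | 0.0650 M | 0.0750 M | 0.0500 M |  | 20 h |
| west | 0.050 M | 0.0650 M | 0.110 M | 0.0500 M |  | 20 h |
| north | 0.050 M | 0.0650 M | 0.170 M | 0.0500 M |  | 20 h |

| run | time / h | electrophile / % | product / % |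
|---|---|---|---|
| Friday's | 1.33 | 85.9 | 14.2 |
| Friday's | 2.50 | 76.9 | 22.8 |
| Friday's | 4.00 | 65.7 | 34.3 |
| Friday's | 5.00 | 61.1 | 38.7 |
| Friday's | 6.00 | 55.7 | 44.7 |
| Friday's | 8.00 | 46.8 | 53.3 |
| Thursday's | 0.500 | 95.6 | 5.4 |
| Thursday's | 1.33 | 85.8 | 13.5 |
| Thursday's | 2.50 | 77.1 | 23.0 |
| Thursday's | 4.00 | 69.1 | 30.7 |
| Thursday's | 5.00 | 63.7 | 36.9 |
| Thursday's | 8.00 | 52.3 | 48.7 |

(scatter of a reading: 1 percentage point)

- acid set free is meant together with its idle adduct
- the numbers in the tables scatter with a standard deviation of 1 percentage point
- on the list of suspects stand: acid set free + scavenger -> scavenged by-product; acid set free -> by-product carried off; electrophile + nucleophile -> acid set free + product; nucleophile + acid set free <-> protonated nucleophile; acid set free + free base <-> salt of the base; nucleophile + acid set free <-> idle adduct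
- no earlier run changes the charge of free base; that part of a forecast is a guess

- part of the electrophile that has reacted at the end, north-west
- part of the electrophile that has reacted at the end, west
- part of the electrophile that has reacted at the end, north
- what raising the concentration of free base from its lowest to its highest value here does to the part of the electrophile that has reacted (changes below 5 percentage points count as none) (it falls / no change / it rises)

Friday's last reading gives 1.75 /M/h. I call this reading the coupling constant k: the pace at which electrophile and nucleophile react, divided by c(electrophile) times c(nucleophile). With k frozen and one nucleophile spent per electrophile, my own reckoning for north-west gives 74.9% reacted at 20 h. That is my mark for a flask that keeps Friday's k to the end.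

Tom and Ruth dispute what free base adds, and no earlier run varies it, so both are guessing. Tom looks at Thursday's run: k leaves 49.7% of the electrophile at 8.00 h, but the reading is 52.3%, a lag of 2.6 percentage points. Stretched in proportion to 20 h, that lag becomes 6.4 points, above the margin of 5 points, so he expects extra free base to win back a real rise.

Ruth answers that at k's pace Thursday's run makes 0.0251 M of acid by then, about its whole scavenger charge. North-west, at k's pace, makes 0.0375 M, less than its 0.0500 M of scavenger.

Ruth's forecast is 71% for north-west, 72% for west and 73% for north, with the trend no change. Her north-west number stands below my mark, since she takes a few points off for acid, and she adds: “Extra base can at most recover that small loss”.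

The flasks give 73.4%, 73.7% and 74.1%, so the trend is no change, a change of 0.66 points, and Tom's rise does not appear here. At the end of north-west, 46% of the scavenger is still there. My mark from k lies 1.5 points above the north-west result, less than the margin. Tom keeps Thursday's run, with half the scavenger, where his lag was read.

    acid set free + scavenger → scavenged by-product (k = 83.0 /M/h)
    acid set free → by-product carried off (k = 0.0180 /h)
    electrophile + nucleophile → acid set free + product (k = 1.90 /M/h)
    nucleophile + acid set free ⇌ protonated nucleophile, settled at all times (K = 260 /M)
    acid set free + free base ⇌ salt of the base (K = 2.70 × 10⁵ /M, k = 9.00 /M/h)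
    nucleophile + acid set free ⇌ idle adduct, settled at all times (K = 72.0 /M)

Take north with 0.26 M of nucleophile, where the limiting reagent is electrophile: k leaves 0.0526% of it at 20 h. The computed flask leaves 0.067%.

The readings stem from a simulated flask from invented constants.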